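The route rests on opening the α-methylene-γ-lactone (ring O6–C12–C11–C7–C6 with its exocyclic C11=C13 methylene, germacrane numbering) to a C7 ethynyl group and a free C6 hydroxyl on the intact ten-membered carbocycle C1–C10. In the last step a palladium-catalysed cyclocarbonylation inserts CO as C12, forming C11–C12 and C12–O6 and closing the cis-fused lactone in one operation, so the Michael-accepting methylene lactone is never carried. The precursor already holds the 4,5-epoxide, the C10=C1 acrylate, the C8 epoxy ester and the C9 acetate. It is assembled by a syn-selective allenylstannane addition (C6–C7), a hydroxyl-directed epoxidation and a Nozaki–Hiyama–Kishi ring closure (C9–C10).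

Key step: step 21

Remark on numbering: germacrane numbering is used throughout. Ring carbons are C1–C10; C11 and C13 are the ethynyl carbons (later the lactone α-carbon and its methylene); C12 is the lactone carbonyl; C14 is the ester carbon on C10; C15 is the methyl on C4.

Remark on configuration (read from the target SMILES): H6 and H7 are cis (cis-fused lactone), C3 and C6 are cis on the epoxide, and O8 and O9 are syn; the descriptors are 4R,5S,6R,7R,8S,9S and 2′S. Cis fusion requires the open-chain alcohol in which O6 and the C8 branch are syn on the C5–C6–C7–C11 zigzag (O6 anti to the ethynyl group along the ring backbone). That isomer is the product of an open-transition-state, Lewis-acid-promoted allenylstannane addition; a closed-transition-state allenylmetal would give the anti isomer and hence the trans-fused lactone. The 4,5-epoxide is the threo epoxy alcohol of the C6 carbinol, so it is introduced by hydroxyl-directed epoxidation after the Lewis-acid step and not carried through it.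

Step 1
Reactants: 1 neryl acetate
Product: 3 (2Z)-3-methyl-6-oxohex-2-en-1-yl acetate, via ozonide 2 (not isolated)
Conditions: O3 (1.0 equiv), CH2Cl2, −78 °C; then PPh3, −78 °C to rt
Reagents that add atoms: ozone, [O-][O+]=O
Why: Chemoselective ozonolysis, since the remote trisubstituted alkene is more electron-rich than the alkene deactivated by the allylic acetate, so one equivalent of ozone should cleave it alone and PPh3 reduces the ozonide to the aldehyde with the Z-alkene untouched.

Step 2
Reactants: 3 (2Z)-3-methyl-6-oxohex-2-en-1-yl acetate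
Product: 4 methyl (2Z,6Z)-8-acetoxy-2-iodo-6-methylocta-2,6-dienoate
Conditions: Ph3P=CHCO2Me, NIS, CH2Cl2, −20 °C; then 3, −20 °C to rt
Reagents that add atoms: methyl (triphenylphosphoranylidene)acetate, COC(=O)C=P(c1ccccc1)(c1ccccc1)c1ccccc1; N-iodosuccinimide, O=C1CCC(=O)N1I
Why: Wittig olefination with the ester-stabilised α-iodo ylide formed in situ by iodination of the phosphorane; as with other stabilised ylides the ester should end up trans to the alkyl chain, which is the (2Z)-iodoenoate (iodine cis to C2) needed for the ring-cis C1=C10 acrylate.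

Step 3
Reactants: 4 methyl (2Z,6Z)-8-acetoxy-2-iodo-6-methylocta-2,6-dienoate
Product: 5 methyl (2Z,6Z)-8-hydroxy-2-iodo-6-methylocta-2,6-dienoate
Conditions: K2CO3 (cat.), MeOH, 0 °C
Reagents that add atoms: none
Why: Base-catalysed transesterification (methanolysis) of the allylic acetate; exchange at the methyl ester is degenerate and the β-substituted α-iodoenoate is a poor Michael acceptor at this temperature.

Step 4
Reactants: 5 methyl (2Z,6Z)-8-hydroxy-2-iodo-6-methylocta-2,6-dienoate
Product: 6 methyl (2Z,6Z)-2-iodo-6-methyl-8-oxoocta-2,6-dienoate (the C6 enal)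
Conditions: MnO2, CH2Cl2, rt
Reagents that add atoms: none
Why: MnO2 oxidation, which is selective for allylic alcohols and is known to convert nerol-type Z-allylic alcohols into Z-enals without geometric isomerisation.

Step 5
Reactants: 7 4-methoxybenzyl alcohol; 8 allyl bromide
Product: 9 allyl 4-methoxybenzyl ether
Conditions: NaH, THF/DMF, 0 °C to rt
Reagents that add atoms: none
Why: Williamson ether synthesis (SN2 of the alkoxide on the allylic bromide).

Step 6
Reactants: 9 allyl 4-methoxybenzyl ether; 10 3-(trimethylsilyl)prop-2-ynal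
Product: 12 (3R,4R)-4-[(4-methoxybenzyl)oxy]-1-(trimethylsilyl)hex-5-en-1-yn-3-ol, via alkoxyallylborane 11 (not isolated)
Conditions: sec-BuLi, THF, −78 °C; (−)-Ipc2BOMe; BF3·OEt2; then 10, −78 °C; NaOH, H2O2
Reagents that add atoms: none
Why: Brown asymmetric γ-alkoxyallylboration, in which kinetic deprotonation gives the chelated (Z)-alkoxyallyl anion and hence the (Z)-allylborane, the chair Zimmerman–Traxler transition state turns Z geometry into the syn ether-alcohol, and the isopinocampheyl groups of the (+)-α-pinene series direct attack to the aldehyde Si face to set C7 (3R) and C8 (4R).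

Step 7
Reactants: 12 (3R,4R)-4-[(4-methoxybenzyl)oxy]-1-(trimethylsilyl)hex-5-en-1-yn-3-ol
Product: 13 (3R,4R)-4-[(4-methoxybenzyl)oxy]hex-5-en-1-yn-3-ol
Conditions: K2CO3, MeOH, rt
Reagents that add atoms: none
Why: Methoxide-mediated protodesilylation of the alkynylsilane, which leaves both stereocentres untouched.

Step 8
Reactants: 13 (3R,4R)-4-[(4-methoxybenzyl)oxy]hex-5-en-1-yn-3-ol
Product: 14 (3R,4R)-4-[(4-methoxybenzyl)oxy]hex-5-en-1-yn-3-yl methanesulfonate
Conditions: MsCl, Et3N, CH2Cl2, −78 to 0 °C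
Reagents that add atoms: methanesulfonyl chloride, CS(=O)(=O)Cl
Why: Sulfonylation of the propargylic alcohol on oxygen, so no bond to the stereocentre is broken.

Step 9
Reactants: 14 (3R,4R)-4-[(4-methoxybenzyl)oxy]hex-5-en-1-yn-3-yl methanesulfonate
Product: 15 tributyl[(4R)-4-[(4-methoxybenzyl)oxy]hexa-1,2,5-trien-1-yl]stannane with aR (M) allene axis
Conditions: Bu3SnH, LiN(iPr)2, THF, 0 °C; CuBr·SMe2, −78 °C; then 14, −78 °C
Reagents that add atoms: tributyltin hydride, CCCC[SnH](CCCC)CCCC
Why: Anti SN2′ displacement of the propargylic mesylate by the stannylcuprate (Marshall allenylstannane synthesis); tin enters at C13 anti to the leaving group, so the C7 centre of 14 is translated into the aR allene axis.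

Step 10
Reactants: 6 methyl (2Z,6Z)-2-iodo-6-methyl-8-oxoocta-2,6-dienoate; 15 the aR allenylstannane
Product: 16 methyl (2Z,6Z,8S,9S,10R)-9-ethynyl-8-hydroxy-2-iodo-10-[(4-methoxybenzyl)oxy]-6-methyldodeca-2,6,11-trienoate (syn homopropargylic alcohol)
Conditions: BF3·OEt2, CH2Cl2, −78 °C
Reagents that add atoms: none
Why: Marshall-type BF3-promoted SE2′ addition of the allenylstannane, in which attack anti to tin transfers the allene axis to C7 and the open, acyclic transition state should give the syn adduct (O6 and the C8 branch syn, as cis lactone fusion requires); the enal is achiral, so C6 and C7 are under reagent control.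

Step 11
Reactants: 16 the syn homopropargylic Z-allylic alcohol
Product: 17 methyl (2Z)-5-[(2R,3S)-3-[(1R,2S,3R)-2-ethynyl-1-hydroxy-3-[(4-methoxybenzyl)oxy]pent-4-en-1-yl]-2-methyloxiran-2-yl]-2-iodopent-2-enoate (4R,5S-epoxy alcohol)
Conditions: mCPBA, NaHCO3, CH2Cl2, 0 °C
Reagents that add atoms: 3-chloroperoxybenzoic acid, OOC(=O)c1cccc(Cl)c1
Why: Hydroxyl-directed (Henbest) epoxidation, where allylic 1,3-strain with the cis C3 substituent holds H6 in the alkene plane and the peracid is delivered to the face of the hydrogen-bonded C6 hydroxyl to give the threo epoxy alcohol (4R,5S); the iodoacrylate, the monosubstituted vinyl group and the alkyne should react far more slowly.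

Step 12
Reactants: 17 the 4,5-epoxy C6 alcohol
Product: 18 methyl (2Z)-5-[(2R,3S)-3-[(1R,2R,3R)-2-ethynyl-3-[(4-methoxybenzyl)oxy]-1-[(triethylsilyl)oxy]pent-4-en-1-yl]-2-methyloxiran-2-yl]-2-iodopent-2-enoate (C6 triethylsilyl ether)
Conditions: TESOTf, 2,6-lutidine, CH2Cl2, −78 °C
Reagents that add atoms: triethylsilyl trifluoromethanesulfonate, CC[Si](CC)(CC)OS(=O)(=O)C(F)(F)F
Why: Silylation of the hindered secondary alcohol with the silyl triflate under lutidine buffering, cold enough to spare the epoxide; the TES group is chosen because it can be removed at the end without touching esters or epoxides.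

Step 13
Reactants: 18 the C6 triethylsilyl ether with terminal vinyl group
Product: 20 methyl (2Z)-5-[(2R,3S)-3-[(1R,2R,3S)-2-ethynyl-3-[(4-methoxybenzyl)oxy]-4-oxo-1-[(triethylsilyl)oxy]butyl]-2-methyloxiran-2-yl]-2-iodopent-2-enoate (C9 seco-aldehyde), via diol 19 (not isolated)
Conditions: OsO4 (cat.), NaIO4, 2,6-lutidine, dioxane/H2O, rt
Reagents that add atoms: osmium tetroxide (catalytic oxygen carrier), O=[Os](=O)(=O)=O; sodium periodate, [Na+].[O-]I(=O)(=O)=O
Why: Lemieux–Johnson oxidation, in which the monosubstituted vinyl group is dihydroxylated much faster than the electron-poor trisubstituted iodoacrylate or the alkyne and periodate cleaves the diol to the C9 aldehyde under lutidine buffering that protects the α-alkoxy stereocentre C8.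

Step 14
Reactants: 20 the C9 seco-aldehyde bearing the C10 alkenyl iodide
Product: 21 methyl (1E,5R,6S,7R,8R,9S,10S)-5,6-epoxy-8-ethynyl-10-hydroxy-9-[(4-methoxybenzyl)oxy]-5-methyl-7-[(triethylsilyl)oxy]cyclodec-1-ene-1-carboxylate (macrocyclic C9 alcohol)
Conditions: CrCl2 (10 equiv), NiCl2 (cat.), DMSO/THF, rt, high dilution
Reagents that add atoms: none
Why: Nozaki–Hiyama–Kishi macrocyclisation, where zerovalent nickel formed from NiCl2 inserts into the C10–I bond, transmetalation gives the alkenylchromium species (trivalent chromium) and this adds to the C9 aldehyde with retention of alkene geometry to close the ten-membered ring; the 9S carbinol (O9 syn to O8) is the one expected if the C8 ether oxygen and the aldehyde oxygen are held syn on chromium in the ring-forming transition state, and this is the least secure stereocentre of the route.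

Step 15
Reactants: 21 the macrocyclic C9 alcohol
Product: 22 methyl (1E,5R,6S,7R,8R,9S,10S)-10-acetoxy-5,6-epoxy-8-ethynyl-9-[(4-methoxybenzyl)oxy]-5-methyl-7-[(triethylsilyl)oxy]cyclodec-1-ene-1-carboxylate (C9 acetate)
Conditions: Ac2O, pyridine, DMAP (cat.), CH2Cl2, 0 °C
Reagents that add atoms: acetic anhydride, CC(=O)OC(C)=O
Why: DMAP-catalysed acylation of the only free hydroxyl, with retention at C9.

Step 16
Reactants: 22 the C9 acetate with C8 4-methoxybenzyl ether
Product: 23 methyl (1E,5R,6S,7R,8R,9S,10S)-10-acetoxy-5,6-epoxy-8-ethynyl-9-hydroxy-5-methyl-7-[(triethylsilyl)oxy]cyclodec-1-ene-1-carboxylate (C8 alcohol)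
Conditions: DDQ, CH2Cl2/pH 7 buffer, 0 °C
Reagents that add atoms: none
Why: Oxidative cleavage of the 4-methoxybenzyl ether by DDQ under neutral buffered conditions, which should leave the silyl ether, the acetate, the epoxide, the alkyne and the electron-poor alkene intact and give little opportunity for acetyl migration.

Step 17
Reactants: 24 methallyl alcohol
Product: 25 (R)-2-methylglycidol, [(2R)-2-methyloxiran-2-yl]methanol
Conditions: Ti(OiPr)4 (cat.), D-(−)-diisopropyl tartrate (cat.), tBuOOH, 4 Å MS, CH2Cl2, −20 °C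
Reagents that add atoms: tert-butyl hydroperoxide, CC(C)(C)OO
Why: Sharpless asymmetric epoxidation, in which the D-(−)-tartrate complex delivers oxygen to the face that gives the 2R epoxy alcohol.

Step 18
Reactants: 25 (R)-2-methylglycidol
Product: 26 (2S)-2-methyloxirane-2-carboxylic acid
Conditions: RuCl3 (cat.), NaIO4, EtOAc/MeCN/H2O, 0 °C to rt
Reagents that add atoms: water, O
Why: Ruthenium tetroxide oxidation of a 2,3-epoxy alcohol to the glycidic acid, with the quaternary stereocentre untouched (the descriptor changes from R to S only through the priority change).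

Step 19
Reactants: 23 the macrocyclic C8 alcohol; 26 (2S)-2-methyloxirane-2-carboxylic acid
Product: 28 methyl (1E,5R,6S,7R,8R,9S,10S)-10-acetoxy-5,6-epoxy-8-ethynyl-5-methyl-9-{[(2S)-2-methyloxirane-2-carbonyl]oxy}-7-[(triethylsilyl)oxy]cyclodec-1-ene-1-carboxylate (C8 epoxy ester), via mixed anhydride 27 (not isolated)
Conditions: 2,4,6-trichlorobenzoyl chloride, Et3N, THF, rt; then 23, DMAP, toluene, rt
Reagents that add atoms: none
Why: Yamaguchi esterification, chosen because the mixed anhydride with DMAP acylates hindered secondary alcohols with quaternary acids quickly enough to outrun acetyl migration from O9; neither C8 nor C2′ is affected.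

Step 20
Reactants: 28 the C8 epoxy ester with C6 triethylsilyl ether
Product: 29 methyl (1E,5R,6S,7R,8S,9S,10S)-10-acetoxy-5,6-epoxy-8-ethynyl-7-hydroxy-5-methyl-9-{[(2S)-2-methyloxirane-2-carbonyl]oxy}cyclodec-1-ene-1-carboxylate (7-ethynyl-6-hydroxy macrocycle)
Conditions: HF·pyridine, pyridine, THF, 0 °C
Reagents that add atoms: none
Why: Fluoride-mediated cleavage of the labile triethylsilyl ether under pyridine-buffered, weakly acidic conditions that should spare both epoxides and avoid base-induced acyl migration.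

Step 21
Reactants: 29 the 7-ethynyl-6-hydroxy macrocycle; 30 carbon monoxide
Product: 31 target CNP0274195.1 (4R,5S,6R,7R,8S,9S,2′S; 6,12-cis-fused α-methylene-γ-lactone)
Conditions: PdCl2(PPh3)2 (10 mol %), SnCl2 (10 mol %), CO (7 atm), MeCN, 65 °C
Reagents that add atoms: none
Why: Divalent palladium takes up CO and the C6 hydroxyl to give an alkoxycarbonylpalladium species (C12–O6 bond), the tethered C11≡C13 alkyne inserts syn into the Pd–C12 bond (C11–C12 bond), and protonolysis of the resulting C13 vinylpalladium releases the exocyclic methylene and returns the catalyst; a hydridopalladium/acylpalladium sequence would form the same two bonds. The closest known reaction type is the palladium-catalysed cyclocarbonylation of but-3-yn-1-ols, including cis- and trans-2-ethynylcycloalkanols, to α-methylene-γ-butyrolactones. The five-membered ring O6–C12–C11–C7–C6 closes in the 5-exo-dig mode, with C13 remaining outside the ring. No stereocentre is created: the cis fusion follows from the C6/C7 configuration set in step 10, and neither centre is touched. The step needs regioselectivity (carbonyl on C11, not C13) and chemoselectivity; the first is enforced by the tether, since only exo insertion gives the five-membered lactone, and the second by O6 being the only free hydroxyl, with O8 and O9 acylated and the acrylate, acetate and epoxides as spectators.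

Compound list
1 | neryl acetate, (2Z)-3,7-dimethylocta-2,6-dien-1-yl acetate | CC(C)=CCC/C(C)=C\COC(C)=O | starting material
2 | 6,7-ozonide of neryl acetate, (2Z)-5-(5,5-dimethyl-1,2,4-trioxolan-3-yl)-3-methylpent-2-en-1-yl acetate | CC1(C)OOC(CC/C(C)=C\COC(C)=O)O1 | intermediate
3 | (2Z)-3-methyl-6-oxohex-2-en-1-yl acetate | O=CCC/C(C)=C\COC(C)=O | intermediate
4 | methyl (2Z,6Z)-8-acetoxy-2-iodo-6-methylocta-2,6-dienoate | COC(=O)/C(I)=C/CC/C(C)=C\COC(C)=O | intermediate
5 | methyl (2Z,6Z)-8-hydroxy-2-iodo-6-methylocta-2,6-dienoate | COC(=O)/C(I)=C/CC/C(C)=C\CO | intermediate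
6 | methyl (2Z,6Z)-2-iodo-6-methyl-8-oxoocta-2,6-dienoate | COC(=O)/C(I)=C/CC/C(C)=C\C=O | intermediate
7 | 4-methoxybenzyl alcohol | COc1ccc(CO)cc1 | starting material
8 | allyl bromide | C=CCBr | starting material
9 | allyl 4-methoxybenzyl ether | C=CCOCc1ccc(OC)cc1 | intermediate
10 | 3-(trimethylsilyl)prop-2-ynal | C[Si](C)(C)C#CC=O | starting material
11 | [(2Z)-3-[(4-methoxybenzyl)oxy]prop-2-en-1-yl]bis(isopinocampheyl)borane, (+)-α-pinene series | COc1ccc(CO/C=C\CB([C@@H]2C[C@@H]3C[C@H]([C@H]2C)C3(C)C)[C@@H]2C[C@@H]3C[C@H]([C@H]2C)C3(C)C)cc1 | intermediate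
12 | (3R,4R)-4-[(4-methoxybenzyl)oxy]-1-(trimethylsilyl)hex-5-en-1-yn-3-ol | C[Si](C)(C)C#C[C@@H](O)[C@H](OCc1ccc(OC)cc1)C=C | intermediate
13 | (3R,4R)-4-[(4-methoxybenzyl)oxy]hex-5-en-1-yn-3-ol | C#C[C@@H](O)[C@H](OCc1ccc(OC)cc1)C=C | intermediate
14 | (3R,4R)-4-[(4-methoxybenzyl)oxy]hex-5-en-1-yn-3-yl methanesulfonate | C#C[C@@H](OS(C)(=O)=O)[C@H](OCc1ccc(OC)cc1)C=C | intermediate
15 | tributyl[(4R)-4-[(4-methoxybenzyl)oxy]hexa-1,2,5-trien-1-yl]stannane, allene axis aR (M) | CCCC[Sn](CCCC)(CCCC)C([H])=[C@]=C([H])[C@H](OCc1ccc(OC)cc1)C=C | intermediate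
16 | methyl (2Z,6Z,8S,9S,10R)-9-ethynyl-8-hydroxy-2-iodo-10-[(4-methoxybenzyl)oxy]-6-methyldodeca-2,6,11-trienoate | C=C[C@@H](OCc1ccc(OC)cc1)[C@@H](C#C)[C@@H](O)/C=C(/C)CC/C=C(\I)C(=O)OC | intermediate
17 | methyl (2Z)-5-[(2R,3S)-3-[(1R,2S,3R)-2-ethynyl-1-hydroxy-3-[(4-methoxybenzyl)oxy]pent-4-en-1-yl]-2-methyloxiran-2-yl]-2-iodopent-2-enoate | C=C[C@@H](OCc1ccc(OC)cc1)[C@@H](C#C)[C@@H](O)[C@@H]1O[C@]1(C)CC/C=C(\I)C(=O)OC | intermediate
18 | methyl (2Z)-5-[(2R,3S)-3-[(1R,2R,3R)-2-ethynyl-3-[(4-methoxybenzyl)oxy]-1-[(triethylsilyl)oxy]pent-4-en-1-yl]-2-methyloxiran-2-yl]-2-iodopent-2-enoate | C=C[C@@H](OCc1ccc(OC)cc1)[C@@H](C#C)[C@@H](O[Si](CC)(CC)CC)[C@@H]1O[C@]1(C)CC/C=C(\I)C(=O)OC | intermediate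
19 | 4,5-diol from dihydroxylation of the vinyl group of 18 (both epimers at the new carbinol) | OCC(O)[C@@H](OCc1ccc(OC)cc1)[C@@H](C#C)[C@@H](O[Si](CC)(CC)CC)[C@@H]1O[C@]1(C)CC/C=C(\I)C(=O)OC | intermediate
20 | methyl (2Z)-5-[(2R,3S)-3-[(1R,2R,3S)-2-ethynyl-3-[(4-methoxybenzyl)oxy]-4-oxo-1-[(triethylsilyl)oxy]butyl]-2-methyloxiran-2-yl]-2-iodopent-2-enoate | O=C[C@@H](OCc1ccc(OC)cc1)[C@@H](C#C)[C@@H](O[Si](CC)(CC)CC)[C@@H]1O[C@]1(C)CC/C=C(\I)C(=O)OC | intermediate
21 | methyl (1E,5R,6S,7R,8R,9S,10S)-5,6-epoxy-8-ethynyl-10-hydroxy-9-[(4-methoxybenzyl)oxy]-5-methyl-7-[(triethylsilyl)oxy]cyclodec-1-ene-1-carboxylate | C#C[C@@H]1[C@H](OCc2ccc(OC)cc2)[C@@H](O)/C(C(=O)OC)=C\CC[C@@]2(C)O[C@H]2[C@@H]1O[Si](CC)(CC)CC | intermediate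
22 | methyl (1E,5R,6S,7R,8R,9S,10S)-10-acetoxy-5,6-epoxy-8-ethynyl-9-[(4-methoxybenzyl)oxy]-5-methyl-7-[(triethylsilyl)oxy]cyclodec-1-ene-1-carboxylate | C#C[C@@H]1[C@H](OCc2ccc(OC)cc2)[C@@H](OC(C)=O)/C(C(=O)OC)=C\CC[C@@]2(C)O[C@H]2[C@@H]1O[Si](CC)(CC)CC | intermediate
23 | methyl (1E,5R,6S,7R,8R,9S,10S)-10-acetoxy-5,6-epoxy-8-ethynyl-9-hydroxy-5-methyl-7-[(triethylsilyl)oxy]cyclodec-1-ene-1-carboxylate | C#C[C@@H]1[C@H](O)[C@@H](OC(C)=O)/C(C(=O)OC)=C\CC[C@@]2(C)O[C@H]2[C@@H]1O[Si](CC)(CC)CC | intermediate
24 | methallyl alcohol | C=C(C)CO | starting material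
25 | (R)-2-methylglycidol, [(2R)-2-methyloxiran-2-yl]methanol | OC[C@]1(C)CO1 | intermediate
26 | (2S)-2-methyloxirane-2-carboxylic acid | OC(=O)[C@]1(C)CO1 | intermediate
27 | (2S)-2-methyloxirane-2-carboxylic 2,4,6-trichlorobenzoic anhydride | O=C(OC(=O)c1c(Cl)cc(Cl)cc1Cl)[C@]1(C)CO1 | intermediate
28 | methyl (1E,5R,6S,7R,8R,9S,10S)-10-acetoxy-5,6-epoxy-8-ethynyl-5-methyl-9-{[(2S)-2-methyloxirane-2-carbonyl]oxy}-7-[(triethylsilyl)oxy]cyclodec-1-ene-1-carboxylate | C#C[C@@H]1[C@H](OC(=O)[C@]2(C)CO2)[C@@H](OC(C)=O)/C(C(=O)OC)=C\CC[C@@]2(C)O[C@H]2[C@@H]1O[Si](CC)(CC)CC | intermediate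
29 | methyl (1E,5R,6S,7R,8S,9S,10S)-10-acetoxy-5,6-epoxy-8-ethynyl-7-hydroxy-5-methyl-9-{[(2S)-2-methyloxirane-2-carbonyl]oxy}cyclodec-1-ene-1-carboxylate (7-ethynyl-6-hydroxy macrocycle) | C#C[C@@H]1[C@H](OC(=O)[C@]2(C)CO2)[C@@H](OC(C)=O)/C(C(=O)OC)=C\CC[C@@]2(C)O[C@H]2[C@@H]1O | intermediate
30 | carbon monoxide | [C-]#[O+] | starting material
31 | CNP0274195.1, the 6,12-cis-fused α-methylene-γ-lactone (4R,5S,6R,7R,8S,9S,2′S in germacrane numbering) | C=C1C(=O)O[C@@H]2[C@H]1[C@H](OC(=O)[C@]1(C)CO1)[C@@H](OC(C)=O)/C(C(=O)OC)=C\CC[C@@]1(C)O[C@@H]21 | target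

Total step count: 21.
Longest linear sequence: 15 steps (steps 5–16 and 19–21, from 4-methoxybenzyl alcohol 7).

Steps most likely to fail

1. Step 21 (cyclocarbonylation). What may go wrong: chloride or tin Lewis-acid opening of the two epoxides, or ionisation of the C9 allylic acetate by reduced palladium, before carbonylation is complete. Fallback: setting out from 29, molybdenum-catalysed Markovnikov hydrostannation (Bu3SnH, Mo(CO)3(CNtBu)3 cat., hydroquinone, THF, 55 °C) should give the C11 tributylstannyl alkene F1. Iododestannylation (I2, CH2Cl2, 0 °C) should give the C11 iodoalkene F2. Carbonylative lactonisation at low temperature (Pd(PPh3)4 cat., CO 1 atm, Et3N, MeCN, rt to 40 °C) then proceeds by oxidative addition of zerovalent palladium into C11–I, CO insertion and capture of the acylpalladium by O6; it comes back to the route at the target 31.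

2. Step 14 (ring closure). What may go wrong: poor facial selectivity in the addition to the C9 aldehyde, so that the 9-epimer forms alone or mixed with 21. Fallback: setting out from 20, the closure is run as before and the 9-epi alcohol F3 (alone or with 21) is oxidised (Dess–Martin periodinane, NaHCO3, CH2Cl2) to the C9 ketone F4. Luche reduction (NaBH4, CeCl3·7H2O, MeOH, −40 °C) should then deliver hydride anti to the C8 benzylic ether in a Felkin–Anh arrangement, which places O9 syn to O8 and comes back to the route at 21.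

3. Step 10 (fragment coupling). What may go wrong: erosion of syn selectivity with the unbranched conjugated aldehyde, or Lewis-acid Z-to-E isomerisation of the enal. Fallback: setting out from 6 and 15, the coupling is run as before; C7 is still fixed by the allene axis, so only C6 is in question. The anti adduct F5, together with any 16, is oxidised (Dess–Martin periodinane, NaHCO3, CH2Cl2) to the C6 ketone F6. Reagent-controlled Corey–Bakshi–Shibata reduction ((S)-2-methyl-CBS-oxazaborolidine, catecholborane, toluene, −78 °C, the alkenyl group acting as the large substituent) should then set 6R and come back to the route at 16 (there designated 8S).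

Further compounds
F1 | step 21 | 29 with the ethynyl group replaced by 1-(tributylstannyl)ethenyl | C=C([Sn](CCCC)(CCCC)CCCC)[C@@H]1[C@H](OC(=O)[C@]2(C)CO2)[C@@H](OC(C)=O)/C(C(=O)OC)=C\CC[C@@]2(C)O[C@H]2[C@@H]1O
F2 | step 21 | 29 with the ethynyl group replaced by 1-iodoethenyl | C=C(I)[C@@H]1[C@H](OC(=O)[C@]2(C)CO2)[C@@H](OC(C)=O)/C(C(=O)OC)=C\CC[C@@]2(C)O[C@H]2[C@@H]1O
F3 | step 14 | 9-epimer of 21 (10R in cyclodecene numbering) | C#C[C@@H]1[C@H](OCc2ccc(OC)cc2)[C@H](O)/C(C(=O)OC)=C\CC[C@@]2(C)O[C@H]2[C@@H]1O[Si](CC)(CC)CC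
F4 | step 14 | 9-oxo analogue of 21 (C9 ketone) | C#C[C@@H]1[C@H](OCc2ccc(OC)cc2)C(=O)/C(C(=O)OC)=C\CC[C@@]2(C)O[C@H]2[C@@H]1O[Si](CC)(CC)CC
F5 | step 10 | methyl (2Z,6Z,8R,9S,10R)-9-ethynyl-8-hydroxy-2-iodo-10-[(4-methoxybenzyl)oxy]-6-methyldodeca-2,6,11-trienoate (C6 epimer of 16) | C=C[C@@H](OCc1ccc(OC)cc1)[C@@H](C#C)[C@H](O)/C=C(/C)CC/C=C(\I)C(=O)OC
F6 | step 10 | methyl (2Z,6Z,9R,10R)-9-ethynyl-2-iodo-10-[(4-methoxybenzyl)oxy]-6-methyl-8-oxododeca-2,6,11-trienoate (C6 ketone) | C=C[C@@H](OCc1ccc(OC)cc1)[C@@H](C#C)C(=O)/C=C(/C)CC/C=C(\I)C(=O)OC
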